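**Plan**

1. Retrosynthesis: the lactone is cut at O–CH2 and at C(=O)–Cα, so the carboxyl carbon leaves as formate and a ring A styrene with a CH2Cl on its allylic carbon remains. Next the bond from that allylic carbon to the benzylic CH2 of ring B is cut (enolate alkylation). Last, C2–C3 of the dihydrofuran ring C (carbenoid C–H insertion), the aryl–C(N2) bond and the benzylic ether are cut.
2. Enabling feature: the lactone α-carbon bears a CH2 bound to guaiacyl ring A, so Cα–CH2–Ar is the retron of a β-alkylstyrene that takes a CO2 radical anion at its non-benzylic carbon. The lactone OCH2 carbon stands 1,3 to Cα, so the new carboxylate can close the five-membered ring on a CH2Cl group.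
3. Forward: ring B (5-iodovanillin) is etherified with the ring D benzyl chloride; ring C is closed by C–H insertion; the benzylic bromide is joined to the ring A styrylacetyl imide; the lactone ring is made last from formate.
4. Stereochemistry: C2 of the dihydrobenzofuran comes from the chiral dirhodium catalyst and C3 from base epimerisation to trans. Lactone C4 comes from the (R)-oxazolidinone auxiliary and lactone C3 from base equilibration to trans.

Key step: step 12

Assumption: for 2-(benzyloxy)aryl diazoacetates the (S)-ligand dirhodium phthaloyl-tert-leucinate is taken to give the 2R cis product, so the (R)-ligand catalyst is used to obtain 2S.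

**Route**

Step 1
Reactants: 1 5-iodovanillin; 2 4-(benzyloxy)-3-methoxybenzyl chloride
Product: 3 4-{[4-(benzyloxy)-3-methoxybenzyl]oxy}-3-iodo-5-methoxybenzaldehyde
Conditions: K2CO3, KI (cat.), DMF, 60 °C
Reagents that add atoms: none
Why: Williamson ether synthesis of an acidic, non-enolisable phenol with a reactive benzylic chloride, which installs the OCH2 group that later becomes C2 of ring C.

Step 2
Reactants: 3 4-{[4-(benzyloxy)-3-methoxybenzyl]oxy}-3-iodo-5-methoxybenzaldehyde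
Product: 4 ethyl 2-diazo-2-(2-{[4-(benzyloxy)-3-methoxybenzyl]oxy}-5-formyl-3-methoxyphenyl)acetate
Conditions: ethyl diazoacetate, Pd(PPh3)4 (5 mol%), Ag2CO3 (0.5 equiv), Et3N, toluene, rt
Reagents that add atoms: ethyl diazoacetate CCOC(=O)C=[N+]=[N-]
Why: palladium-catalysed C–H arylation of an acceptor diazo compound by an aryl iodide (oxidative addition, silver-assisted deprotonative transfer of the diazo carbon, reductive elimination) should give the aryl diazoacetate at room temperature with the diazo group intact.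

Step 3
Reactants: 4 ethyl 2-diazo-2-(2-{[4-(benzyloxy)-3-methoxybenzyl]oxy}-5-formyl-3-methoxyphenyl)acetate
Product: 5 ethyl (2S,3R)-2-[4-(benzyloxy)-3-methoxyphenyl]-5-formyl-7-methoxy-2,3-dihydro-1-benzofuran-3-carboxylate
Conditions: dirhodium tetrakis[N-phthaloyl-(R)-tert-leucinate] Rh2(R-PTTL)4 (2 mol%), toluene, −60 °C
Reagents that add atoms: none
Why: intramolecular 1,5 C–H insertion of the donor/acceptor rhodium carbenoid into the ether OCH2 (activated by oxygen and by electron-rich ring D) closes ring C as the cis isomer, and the chiral carboxylate ligands select one enantiotopic hydrogen to set C2 as S.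

Step 4
Reactants: 5 ethyl (2S,3R)-2-[4-(benzyloxy)-3-methoxyphenyl]-5-formyl-7-methoxy-2,3-dihydro-1-benzofuran-3-carboxylate
Product: 7 ethyl (2S,3S)-2-[4-(benzyloxy)-3-methoxyphenyl]-5-(hydroxymethyl)-7-methoxy-2,3-dihydro-1-benzofuran-3-carboxylate, via cis hydroxymethyl ester 6 (not isolated)
Conditions: NaBH4, EtOH, 0 °C; then NaOEt (0.3 equiv), EtOH, rt
Reagents that add atoms: none
Why: chemoselective borohydride reduction of the aldehyde, then ethoxide-catalysed epimerisation at C3 (α to the ester) to the thermodynamically preferred 2,3-trans ester with C2 untouched; reducing first makes the ring phenoxide a poor leaving group and so disfavours E1cB ring opening.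

Step 5
Reactants: 7 ethyl (2S,3S)-2-[4-(benzyloxy)-3-methoxyphenyl]-5-(hydroxymethyl)-7-methoxy-2,3-dihydro-1-benzofuran-3-carboxylate
Product: 8 ethyl (2S,3S)-2-[4-(benzyloxy)-3-methoxyphenyl]-5-(bromomethyl)-7-methoxy-2,3-dihydro-1-benzofuran-3-carboxylate
Conditions: CBr4, PPh3, CH2Cl2, 0 °C
Reagents that add atoms: carbon tetrabromide BrC(Br)(Br)Br
Why: Appel reaction turns the benzylic alcohol into the bromide under neutral conditions that leave the ester and the benzylic ring ether alone.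

Step 6
Reactants: 9 4-(benzyloxy)-3-methoxybenzaldehyde; 10 (2-carboxyethyl)triphenylphosphonium bromide
Product: 12 (E)-4-[4-(benzyloxy)-3-methoxyphenyl]but-3-enoic acid, via phosphorus ylide 11 (not isolated)
Conditions: NaN(SiMe3)2 (2.1 equiv), THF, 0 °C to rt; then aq. HCl
Reagents that add atoms: none
Why: Wittig olefination with the carboxylate-bearing ylide gives the β,γ-unsaturated acid, expected mainly as the E alkene; the geometry is of no consequence because the alkene is consumed in step 12.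

Step 7
Reactants: 12 (E)-4-[4-(benzyloxy)-3-methoxyphenyl]but-3-enoic acid; 13 (R)-4-benzyl-1,3-oxazolidin-2-one
Product: 15 (4R)-4-benzyl-3-{(3E)-4-[4-(benzyloxy)-3-methoxyphenyl]but-3-enoyl}-1,3-oxazolidin-2-one, via pivalic mixed anhydride 14 (not isolated)
Conditions: t-BuCOCl, Et3N, THF, −20 °C; then 13, LiCl, rt
Reagents that add atoms: none
Why: mixed-anhydride N-acylation of the oxazolidinone under LiCl/Et3N avoids strong base that could move the styryl double bond into conjugation with the carbonyl.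

Step 8
Reactants: 15 (4R)-4-benzyl-3-{(3E)-4-[4-(benzyloxy)-3-methoxyphenyl]but-3-enoyl}-1,3-oxazolidin-2-one; 8 ethyl (2S,3S)-2-[4-(benzyloxy)-3-methoxyphenyl]-5-(bromomethyl)-7-methoxy-2,3-dihydro-1-benzofuran-3-carboxylate
Product: 17 ethyl (2S,3S)-5-[(2R,3E)-2-{[(4R)-4-benzyl-2-oxo-1,3-oxazolidin-3-yl]carbonyl}-4-[4-(benzyloxy)-3-methoxyphenyl]but-3-en-1-yl]-2-[4-(benzyloxy)-3-methoxyphenyl]-7-methoxy-2,3-dihydro-1-benzofuran-3-carboxylate, via sodium Z-enolate 16 (not isolated)
Conditions: NaN(SiMe3)2 (1.0 equiv), THF, −78 °C; then 8, −78 to −40 °C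
Reagents that add atoms: none
Why: oxazolidinone-auxiliary (Evans) alkylation of the chelated Z-dienolate at its α-carbon, on the face away from the auxiliary benzyl group, should set the future lactone C4 as R; the less basic imide enolate should not deprotonate the ester of 8.

Step 9
Reactants: 17 the alkylated imide
Product: 18 ethyl (2S,3S)-5-[(2R,3E)-4-[4-(benzyloxy)-3-methoxyphenyl]-2-(hydroxymethyl)but-3-en-1-yl]-2-[4-(benzyloxy)-3-methoxyphenyl]-7-methoxy-2,3-dihydro-1-benzofuran-3-carboxylate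
Conditions: LiBH4 (1.2 equiv), MeOH (1.2 equiv), THF/Et2O, 0 °C
Reagents that add atoms: none
Why: reductive cleavage of the N-acyl oxazolidinone, whose imide carbonyl is far more electrophilic than the hindered secondary ethyl ester, should give the primary alcohol quickly enough that the α-centre does not epimerise.

Step 10
Reactants: 18 the primary alcohol
Product: 19 ethyl (2S,3S)-5-[(2R,3E)-4-[4-(benzyloxy)-3-methoxyphenyl]-2-(chloromethyl)but-3-en-1-yl]-2-[4-(benzyloxy)-3-methoxyphenyl]-7-methoxy-2,3-dihydro-1-benzofuran-3-carboxylate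
Conditions: PPh3, N-chlorosuccinimide (premixed), THF, 0 °C to rt
Reagents that add atoms: N-chlorosuccinimide O=C1CCC(=O)N1Cl
Why: Appel-type chlorination through the alkoxyphosphonium salt is an SN2 reaction at the primary carbon and does not involve the neighbouring stereocentre.

Step 11
Reactants: 19 the chloro ester
Product: 20 {(2S,3R)-2-[4-(benzyloxy)-3-methoxyphenyl]-5-[(2R,3E)-4-[4-(benzyloxy)-3-methoxyphenyl]-2-(chloromethyl)but-3-en-1-yl]-7-methoxy-2,3-dihydro-1-benzofuran-3-yl}methanol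
Conditions: i-Bu2AlH (3 equiv), CH2Cl2, −78 to 0 °C
Reagents that add atoms: none
Why: diisobutylaluminium hydride reduction of the ester to the primary alcohol leaves the alkyl chloride, the styrene and the benzyl ethers untouched, and removes the last epimerisable centre of ring C.

Step 12
Reactants: 20 the chloro alcohol
Product: 22 (3RS,4R)-3-[4-(benzyloxy)-3-methoxybenzyl]-4-({(2S,3R)-2-[4-(benzyloxy)-3-methoxyphenyl]-3-(hydroxymethyl)-7-methoxy-2,3-dihydro-1-benzofuran-5-yl}methyl)oxolan-2-one, via chloro carboxylate 21 (not isolated)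
Conditions: HCO2K (4 equiv), 4CzIPN (1,2,3,5-tetrakis(carbazol-9-yl)-4,6-dicyanobenzene, 1 mol%), 1-adamantanethiol (20 mol%), DMSO, 450 nm LEDs, rt; then 50 °C
Reagents that add atoms: potassium formate [K+].[O-]C=O
Why: Proposed new method: the excited photocatalyst starts a chain in which the thiyl radical abstracts the formyl hydrogen of formate, and the CO2 radical anion adds to the styrene carbon remote from ring A to give a benzylic radical that ring A stabilises and that takes a hydrogen atom back from the thiol; the γ-chloro carboxylate 21 then displaces chloride from the CH2Cl carbon. The closest known reactions are the thiol/formate photochemical anti-Markovnikov hydrocarboxylation of styrenes and the lactonisation of 4-halobutanoates, which have not been joined in one operation on a styrene that carries the halide. The one ring formed, the oxolanone, closes 5-exo-tet by SN2 at a primary carbon, so the C4 centre set in step 8 is not touched. The new centre at lactone C3 arises in the radical addition under only weak 1,2-induction from C4 and is expected as an epimer mixture, which step 13 corrects by equilibration. The step needs regioselectivity (C–C bond at the non-benzylic alkene carbon), secured by conjugation of the alkene with ring A, and chemoselectivity (C–Cl intact until the carboxylate exists), secured by a primary alkyl chloride that lies beyond the reducing power of the CO2 radical anion and by a tertiary thiol that is not deprotonated by formate.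

Step 13
Reactants: 22 the lactone C3 epimer mixture
Product: 23 (3R,4R)-3-[4-(benzyloxy)-3-methoxybenzyl]-4-({(2S,3R)-2-[4-(benzyloxy)-3-methoxyphenyl]-3-(hydroxymethyl)-7-methoxy-2,3-dihydro-1-benzofuran-5-yl}methyl)oxolan-2-one
Conditions: DBU, toluene, 80 °C
Reagents that add atoms: none
Why: base-mediated epimerisation through the lactone enolate should converge on the thermodynamically preferred trans-3,4-dibenzyl lactone, with the fixed C4 centre directing C3 to R.

Step 14
Reactants: 23 the trans lactone bis(benzyl ether)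
Product: 24 lappaol A
Conditions: H2 (1 atm), 10% Pd/C, EtOAc/MeOH, rt
Reagents that add atoms: none
Why: hydrogenolysis of the two aryl benzyl ethers under mild conditions should free both phenols without cleaving the lactone or the benzylic C2–O bond of ring C.

**Compound list**

1 | 5-iodovanillin (4-hydroxy-3-iodo-5-methoxybenzaldehyde) | O=Cc1cc(I)c(O)c(OC)c1 | starting material
2 | 4-(benzyloxy)-3-methoxybenzyl chloride | ClCc1ccc(OCc2ccccc2)c(OC)c1 | starting material
3 | 4-{[4-(benzyloxy)-3-methoxybenzyl]oxy}-3-iodo-5-methoxybenzaldehyde | O=Cc1cc(I)c(OCc2ccc(OCc3ccccc3)c(OC)c2)c(OC)c1 | intermediate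
4 | ethyl 2-diazo-2-(2-{[4-(benzyloxy)-3-methoxybenzyl]oxy}-5-formyl-3-methoxyphenyl)acetate | CCOC(=O)C(=[N+]=[N-])c1cc(C=O)cc(OC)c1OCc1ccc(OCc2ccccc2)c(OC)c1 | intermediate
5 | ethyl (2S,3R)-2-[4-(benzyloxy)-3-methoxyphenyl]-5-formyl-7-methoxy-2,3-dihydro-1-benzofuran-3-carboxylate (cis) | O=Cc1cc(OC)c2c(c1)[C@@H](C(=O)OCC)[C@@H](c1ccc(OCc3ccccc3)c(OC)c1)O2 | intermediate
6 | ethyl (2S,3R)-2-[4-(benzyloxy)-3-methoxyphenyl]-5-(hydroxymethyl)-7-methoxy-2,3-dihydro-1-benzofuran-3-carboxylate (cis) | OCc1cc(OC)c2c(c1)[C@@H](C(=O)OCC)[C@@H](c1ccc(OCc3ccccc3)c(OC)c1)O2 | intermediate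
7 | ethyl (2S,3S)-2-[4-(benzyloxy)-3-methoxyphenyl]-5-(hydroxymethyl)-7-methoxy-2,3-dihydro-1-benzofuran-3-carboxylate (trans) | OCc1cc(OC)c2c(c1)[C@H](C(=O)OCC)[C@@H](c1ccc(OCc3ccccc3)c(OC)c1)O2 | intermediate
8 | ethyl (2S,3S)-2-[4-(benzyloxy)-3-methoxyphenyl]-5-(bromomethyl)-7-methoxy-2,3-dihydro-1-benzofuran-3-carboxylate | BrCc1cc(OC)c2c(c1)[C@H](C(=O)OCC)[C@@H](c1ccc(OCc3ccccc3)c(OC)c1)O2 | intermediate
9 | 4-(benzyloxy)-3-methoxybenzaldehyde | O=Cc1ccc(OCc2ccccc2)c(OC)c1 | starting material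
10 | (2-carboxyethyl)triphenylphosphonium bromide | OC(=O)CC[P+](c1ccccc1)(c1ccccc1)c1ccccc1.[Br-] | starting material
11 | sodium 3-(triphenylphosphoranylidene)propanoate (ylide) | [Na+].[O-]C(=O)CC=P(c1ccccc1)(c1ccccc1)c1ccccc1 | intermediate
12 | (E)-4-[4-(benzyloxy)-3-methoxyphenyl]but-3-enoic acid | OC(=O)C/C=C/c1ccc(OCc2ccccc2)c(OC)c1 | intermediate
13 | (R)-4-benzyl-1,3-oxazolidin-2-one | O=C1N[C@H](Cc2ccccc2)CO1 | starting material
14 | (E)-4-[4-(benzyloxy)-3-methoxyphenyl]but-3-enoic pivalic anhydride | CC(C)(C)C(=O)OC(=O)C/C=C/c1ccc(OCc2ccccc2)c(OC)c1 | intermediate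
15 | (4R)-4-benzyl-3-{(3E)-4-[4-(benzyloxy)-3-methoxyphenyl]but-3-enoyl}-1,3-oxazolidin-2-one | O=C(C/C=C/c1ccc(OCc2ccccc2)c(OC)c1)N1[C@H](Cc2ccccc2)COC1=O | intermediate
16 | sodium Z-enolate (dienolate) of 15 | [Na+].[O-]/C(=C\C=C\c1ccc(OCc2ccccc2)c(OC)c1)N1[C@H](Cc2ccccc2)COC1=O | intermediate
17 | ethyl (2S,3S)-5-[(2R,3E)-2-{[(4R)-4-benzyl-2-oxo-1,3-oxazolidin-3-yl]carbonyl}-4-[4-(benzyloxy)-3-methoxyphenyl]but-3-en-1-yl]-2-[4-(benzyloxy)-3-methoxyphenyl]-7-methoxy-2,3-dihydro-1-benzofuran-3-carboxylate | O=C([C@H](Cc1cc(OC)c2c(c1)[C@H](C(=O)OCC)[C@@H](c1ccc(OCc3ccccc3)c(OC)c1)O2)/C=C/c1ccc(OCc2ccccc2)c(OC)c1)N1[C@H](Cc2ccccc2)COC1=O | intermediate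
18 | ethyl (2S,3S)-5-[(2R,3E)-4-[4-(benzyloxy)-3-methoxyphenyl]-2-(hydroxymethyl)but-3-en-1-yl]-2-[4-(benzyloxy)-3-methoxyphenyl]-7-methoxy-2,3-dihydro-1-benzofuran-3-carboxylate | OC[C@H](Cc1cc(OC)c2c(c1)[C@H](C(=O)OCC)[C@@H](c1ccc(OCc3ccccc3)c(OC)c1)O2)/C=C/c1ccc(OCc2ccccc2)c(OC)c1 | intermediate
19 | ethyl (2S,3S)-5-[(2R,3E)-4-[4-(benzyloxy)-3-methoxyphenyl]-2-(chloromethyl)but-3-en-1-yl]-2-[4-(benzyloxy)-3-methoxyphenyl]-7-methoxy-2,3-dihydro-1-benzofuran-3-carboxylate | ClC[C@H](Cc1cc(OC)c2c(c1)[C@H](C(=O)OCC)[C@@H](c1ccc(OCc3ccccc3)c(OC)c1)O2)/C=C/c1ccc(OCc2ccccc2)c(OC)c1 | intermediate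
20 | {(2S,3R)-2-[4-(benzyloxy)-3-methoxyphenyl]-5-[(2R,3E)-4-[4-(benzyloxy)-3-methoxyphenyl]-2-(chloromethyl)but-3-en-1-yl]-7-methoxy-2,3-dihydro-1-benzofuran-3-yl}methanol | ClC[C@H](Cc1cc(OC)c2c(c1)[C@H](CO)[C@@H](c1ccc(OCc3ccccc3)c(OC)c1)O2)/C=C/c1ccc(OCc2ccccc2)c(OC)c1 | intermediate
21 | potassium (2RS,3R)-2-[4-(benzyloxy)-3-methoxybenzyl]-4-chloro-3-({(2S,3R)-2-[4-(benzyloxy)-3-methoxyphenyl]-3-(hydroxymethyl)-7-methoxy-2,3-dihydro-1-benzofuran-5-yl}methyl)butanoate | [K+].[O-]C(=O)C(Cc1ccc(OCc2ccccc2)c(OC)c1)[C@H](CCl)Cc1cc(OC)c2c(c1)[C@H](CO)[C@@H](c1ccc(OCc3ccccc3)c(OC)c1)O2 | intermediate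
22 | (3RS,4R)-3-[4-(benzyloxy)-3-methoxybenzyl]-4-({(2S,3R)-2-[4-(benzyloxy)-3-methoxyphenyl]-3-(hydroxymethyl)-7-methoxy-2,3-dihydro-1-benzofuran-5-yl}methyl)oxolan-2-one (C3 epimer mixture) | COc1cc(CC2C(=O)OC[C@@H]2Cc2cc(OC)c3c(c2)[C@H](CO)[C@@H](c2ccc(OCc4ccccc4)c(OC)c2)O3)ccc1OCc1ccccc1 | intermediate
23 | (3R,4R)-3-[4-(benzyloxy)-3-methoxybenzyl]-4-({(2S,3R)-2-[4-(benzyloxy)-3-methoxyphenyl]-3-(hydroxymethyl)-7-methoxy-2,3-dihydro-1-benzofuran-5-yl}methyl)oxolan-2-one | COc1cc(C[C@H]2C(=O)OC[C@@H]2Cc2cc(OC)c3c(c2)[C@H](CO)[C@@H](c2ccc(OCc4ccccc4)c(OC)c2)O3)ccc1OCc1ccccc1 | intermediate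
24 | lappaol A, (3R,4R)-3-(4-hydroxy-3-methoxybenzyl)-4-({(2S,3R)-2-(4-hydroxy-3-methoxyphenyl)-3-(hydroxymethyl)-7-methoxy-2,3-dihydro-1-benzofuran-5-yl}methyl)oxolan-2-one | COc1cc(C[C@H]2C(=O)OC[C@@H]2Cc2cc(OC)c3c(c2)[C@H](CO)[C@@H](c2ccc(O)c(OC)c2)O3)ccc1O | target

**Step count and risks**

Total steps: 14. Longest linear sequence: 12 steps (steps 1 to 5, then 8 to 14); steps 6 and 7 form the side branch.

Steps most likely to fail:

1. Step 12 (the step labelled as a proposed new method). The addition of the nucleophilic CO2 radical anion to the electron-rich, β-branched styrene may be slow. Chloride may be substituted by formate or thiolate before carboxylation, or the benzylic radical may couple instead of taking up hydrogen. Fallback with known chemistry, which separates the two bond formations and closes the ring by acyl substitution: from 18, LiAlH4 (THF, 0 °C) reduces the ethyl ester to the diol (2R,3E)-4-[4-(benzyloxy)-3-methoxyphenyl]-2-({(2S,3R)-2-[4-(benzyloxy)-3-methoxyphenyl]-3-(hydroxymethyl)-7-methoxy-2,3-dihydro-1-benzofuran-5-yl}methyl)but-3-en-1-ol F1. The known thiol/formate photochemical hydrocarboxylation of the styrene (HCO2K, 4CzIPN, thiol, DMSO, 450 nm), now with no electrophilic carbon in the substrate, gives the dihydroxy acid (2RS,3R)-2-[4-(benzyloxy)-3-methoxybenzyl]-4-hydroxy-3-({(2S,3R)-2-[4-(benzyloxy)-3-methoxyphenyl]-3-(hydroxymethyl)-7-methoxy-2,3-dihydro-1-benzofuran-5-yl}methyl)butanoic acid F2. On acidification (TsOH, toluene, rt) F2 lactonises to 22, where the route resumes with step 13.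

2. Step 2. The diazoacetate may add to the aldehyde under the basic conditions, or oxidative addition and transfer at the ortho-alkoxy iodide may be slow enough for the diazo compound to decompose on palladium. Fallback, which builds the arylacetate first and introduces the diazo group last: from 3, copper-catalysed arylation of diethyl malonate (CuI, 2-picolinic acid, Cs2CO3, dioxane) gives diethyl 2-(2-{[4-(benzyloxy)-3-methoxybenzyl]oxy}-5-formyl-3-methoxyphenyl)malonate F3. Krapcho dealkoxycarbonylation (LiCl, wet DMSO, 130 °C) gives ethyl 2-(2-{[4-(benzyloxy)-3-methoxybenzyl]oxy}-5-formyl-3-methoxyphenyl)acetate F4. Regitz diazo transfer (4-acetamidobenzenesulfonyl azide, DBU, MeCN) returns to 4.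

3. Step 3. Facial selectivity at the carbenoid C–H insertion may be poor on this heavily oxygenated substrate, or the sense of induction may be opposite to the one assumed, so that C2 is not obtained as one enantiomer. Fallback, which replaces catalyst control by separation of diastereomers formed with the enantiopure imide: from 4, the insertion is run with achiral Rh2(OAc)4 (CH2Cl2, rt) and gives 5 together with its enantiomer ethyl (2R,3S)-2-[4-(benzyloxy)-3-methoxyphenyl]-5-formyl-7-methoxy-2,3-dihydro-1-benzofuran-3-carboxylate F5. Step 4 then gives 7 and its enantiomer ethyl (2R,3R)-2-[4-(benzyloxy)-3-methoxyphenyl]-5-(hydroxymethyl)-7-methoxy-2,3-dihydro-1-benzofuran-3-carboxylate F7, by way of 6 and ethyl (2R,3S)-2-[4-(benzyloxy)-3-methoxyphenyl]-5-(hydroxymethyl)-7-methoxy-2,3-dihydro-1-benzofuran-3-carboxylate F6. Step 5 gives 8 and its enantiomer ethyl (2R,3R)-2-[4-(benzyloxy)-3-methoxyphenyl]-5-(bromomethyl)-7-methoxy-2,3-dihydro-1-benzofuran-3-carboxylate F8. Alkylation of enolate 16 with this racemic bromide gives 17 and its diastereomer ethyl (2R,3R)-5-[(2R,3E)-2-{[(4R)-4-benzyl-2-oxo-1,3-oxazolidin-3-yl]carbonyl}-4-[4-(benzyloxy)-3-methoxyphenyl]but-3-en-1-yl]-2-[4-(benzyloxy)-3-methoxyphenyl]-7-methoxy-2,3-dihydro-1-benzofuran-3-carboxylate F9. The two are separated by chromatography or crystallisation, and 17 goes on to step 9.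

Further compounds
F1 | step 12 | (2R,3E)-4-[4-(benzyloxy)-3-methoxyphenyl]-2-({(2S,3R)-2-[4-(benzyloxy)-3-methoxyphenyl]-3-(hydroxymethyl)-7-methoxy-2,3-dihydro-1-benzofuran-5-yl}methyl)but-3-en-1-ol | OC[C@H](Cc1cc(OC)c2c(c1)[C@H](CO)[C@@H](c1ccc(OCc3ccccc3)c(OC)c1)O2)/C=C/c1ccc(OCc2ccccc2)c(OC)c1
F2 | step 12 | (2RS,3R)-2-[4-(benzyloxy)-3-methoxybenzyl]-4-hydroxy-3-({(2S,3R)-2-[4-(benzyloxy)-3-methoxyphenyl]-3-(hydroxymethyl)-7-methoxy-2,3-dihydro-1-benzofuran-5-yl}methyl)butanoic acid | OC(=O)C(Cc1ccc(OCc2ccccc2)c(OC)c1)[C@H](CO)Cc1cc(OC)c2c(c1)[C@H](CO)[C@@H](c1ccc(OCc3ccccc3)c(OC)c1)O2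
F3 | step 2 | diethyl 2-(2-{[4-(benzyloxy)-3-methoxybenzyl]oxy}-5-formyl-3-methoxyphenyl)malonate | CCOC(=O)C(C(=O)OCC)c1cc(C=O)cc(OC)c1OCc1ccc(OCc2ccccc2)c(OC)c1
F4 | step 2 | ethyl 2-(2-{[4-(benzyloxy)-3-methoxybenzyl]oxy}-5-formyl-3-methoxyphenyl)acetate | CCOC(=O)Cc1cc(C=O)cc(OC)c1OCc1ccc(OCc2ccccc2)c(OC)c1
F5 | step 3 | ethyl (2R,3S)-2-[4-(benzyloxy)-3-methoxyphenyl]-5-formyl-7-methoxy-2,3-dihydro-1-benzofuran-3-carboxylate | O=Cc1cc(OC)c2c(c1)[C@H](C(=O)OCC)[C@H](c1ccc(OCc3ccccc3)c(OC)c1)O2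
F6 | step 3 | ethyl (2R,3S)-2-[4-(benzyloxy)-3-methoxyphenyl]-5-(hydroxymethyl)-7-methoxy-2,3-dihydro-1-benzofuran-3-carboxylate | OCc1cc(OC)c2c(c1)[C@H](C(=O)OCC)[C@H](c1ccc(OCc3ccccc3)c(OC)c1)O2
F7 | step 3 | ethyl (2R,3R)-2-[4-(benzyloxy)-3-methoxyphenyl]-5-(hydroxymethyl)-7-methoxy-2,3-dihydro-1-benzofuran-3-carboxylate | OCc1cc(OC)c2c(c1)[C@@H](C(=O)OCC)[C@H](c1ccc(OCc3ccccc3)c(OC)c1)O2
F8 | step 3 | ethyl (2R,3R)-2-[4-(benzyloxy)-3-methoxyphenyl]-5-(bromomethyl)-7-methoxy-2,3-dihydro-1-benzofuran-3-carboxylate | BrCc1cc(OC)c2c(c1)[C@@H](C(=O)OCC)[C@H](c1ccc(OCc3ccccc3)c(OC)c1)O2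
F9 | step 3 | ethyl (2R,3R)-5-[(2R,3E)-2-{[(4R)-4-benzyl-2-oxo-1,3-oxazolidin-3-yl]carbonyl}-4-[4-(benzyloxy)-3-methoxyphenyl]but-3-en-1-yl]-2-[4-(benzyloxy)-3-methoxyphenyl]-7-methoxy-2,3-dihydro-1-benzofuran-3-carboxylate | O=C([C@H](Cc1cc(OC)c2c(c1)[C@@H](C(=O)OCC)[C@H](c1ccc(OCc3ccccc3)c(OC)c1)O2)/C=C/c1ccc(OCc2ccccc2)c(OC)c1)N1[C@H](Cc2ccccc2)COC1=O
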